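## Retrosynthetic overview

1. The target is (6R,6'R)-ε,ε-carotene. Each C6–H stereocentre, together with its C4=C5 bond, is traced back by a retro-ene 1,3-transposition to an allylic diazene C4–N=NH on a β-ring (C5=C6).
2. Both C4–N bonds come from one catalyst-controlled, enantioconvergent allylic C–N bond formation between isozeaxanthin (any stereoisomer) and the sulfonyl hydrazone IPNBSH. This step defines the stereochemistry.
3. Isozeaxanthin comes from commercial canthaxanthin by hydride reduction.
4. No ring and no C–C bond is formed. Both six-membered rings and the whole C40 polyene are bought with canthaxanthin; only the end groups are edited (C=O → C–OH → C–N → C–H).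

Assumptions: crystalline canthaxanthin (1) and IPNBSH (3) are bought. The new catalyst is defined as the TRIP enantiomer that gives 4R; a test run on 4-hydroxy-β-ionone settles the choice. The two end groups react independently in every step, and each compound is numbered at the stage where both ends have reacted.

## Route

Step 1
Reactants: 1 canthaxanthin ((all-E)-β,β-carotene-4,4'-dione)
Product: 2 isozeaxanthin ((all-E)-β,β-carotene-4,4'-diol, mixture of the (4R,4'R), (4S,4'S) and meso isomers)
Conditions: NaBH4, CH2Cl2/EtOH 1:1, 0 → 23 °C, dark, Ar; NaHCO3 work-up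
Reagents that add atoms: none
Why: Borohydride 1,2-reduction of the two enone carbonyls, whose β-carbon (C6) is fully substituted so conjugate reduction does not compete; the C4 configuration formed here does not matter because both centres are erased by ionisation in step 2.

Step 2
Reactants: 2 isozeaxanthin; 3 IPNBSH (N-isopropylidene-N'-(2-nitrobenzenesulfonyl)hydrazine), 2.3 equiv
Product: 4 (4R,4'R)-4,4'-bis[1-(2-nitrophenylsulfonyl)-2-(propan-2-ylidene)hydrazin-1-yl]-β,β-carotene
Conditions: TRIP (3,3'-bis(2,4,6-triisopropylphenyl)-BINOL hydrogen phosphate, 10 mol %, enantiomer giving 4R,4'R), 5 Å MS, CH2Cl2/toluene 1:1, 0.01 M, −40 °C, dark, Ar; then Et3N (20 mol %), Et3N-deactivated SiO2, recrystallisation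
Reagents that add atoms: IPNBSH (compound 3), CC(C)=NNS(=O)(=O)c1ccccc1[N+](=O)[O-]
Why: Proposed new method: a chiral phosphoric acid catalysed, enantioconvergent dehydrative SN1 N-allylation of a sulfonyl hydrazone, in which the acid ionises either C4 epimer to the polyene-delocalised C4 cation held as a contact ion pair with the chiral phosphate, whose second oxygen hydrogen-bonds the acidic N–H of 3 and delivers nitrogen to one face of C4 (attack at C4 restores the full undecaene chromophore, as in the known acid-catalysed conversion of 4-hydroxy carotenoids into 4-alkoxy carotenoids), so both C4–N centres are set as R under catalyst control whatever the configuration of 2, with water as the only by-product; the closest known reaction types are chiral phosphoric acid catalysed asymmetric SN1 substitutions of stabilised allylic and benzylic alcohols (counteranion-directed catalysis) and the Mitsunobu or Pd-catalysed N-allylation of IPNBSH.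

Step 3
Reactants: 4 (4R,4'R)-bis(N-sulfonyl hydrazone) adduct
Product: 7 (6R,6'R)-ε,ε-carotene (all-E), via bis(sulfonylhydrazine) 5 (not isolated), via bis(diazene) 6 (not isolated)
Conditions: THF/CF3CH2OH/H2O 2:1:1, 23 °C, dark, Ar; NaHCO3 wash; crystallisation of the all-E isomer
Reagents that add atoms: none
Why: Hydrolysis of the hydrazone gives the N-allyl-N-sulfonylhydrazine 5, which loses 2-nitrobenzenesulfinic acid to the allylic monoalkyl diazene 6, and the retro-ene loss of N2 (Myers–Movassaghi reductive allylic transposition) delivers the N–H hydrogen suprafacially from C4 to C6 while the double bond moves to C4=C5, so each (4R) C–N centre becomes a (6R) C–H centre.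

## Compound list

1 | canthaxanthin, (all-E)-β,β-carotene-4,4'-dione | CC1=C(/C=C/C(C)=C/C=C/C(C)=C/C=C/C=C(C)/C=C/C=C(C)/C=C/C2=C(C)C(=O)CCC2(C)C)C(C)(C)CCC1=O | starting material
2 | isozeaxanthin, (all-E)-β,β-carotene-4,4'-diol (mixture of 4,4' stereoisomers) | CC1=C(/C=C/C(C)=C/C=C/C(C)=C/C=C/C=C(C)/C=C/C=C(C)/C=C/C2=C(C)C(O)CCC2(C)C)C(C)(C)CCC1O | intermediate
3 | IPNBSH, N-isopropylidene-N'-(2-nitrobenzenesulfonyl)hydrazine | CC(C)=NNS(=O)(=O)c1ccccc1[N+](=O)[O-] | starting material
4 | (4R,4'R)-4,4'-bis[1-(2-nitrophenylsulfonyl)-2-(propan-2-ylidene)hydrazin-1-yl]-β,β-carotene | CC1=C(/C=C/C(C)=C/C=C/C(C)=C/C=C/C=C(C)/C=C/C=C(C)/C=C/C2=C(C)[C@H](N(N=C(C)C)S(=O)(=O)c3ccccc3[N+](=O)[O-])CCC2(C)C)C(C)(C)CC[C@H]1N(N=C(C)C)S(=O)(=O)c1ccccc1[N+](=O)[O-] | intermediate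
5 | (4R,4'R)-4,4'-bis[1-(2-nitrophenylsulfonyl)hydrazin-1-yl]-β,β-carotene | CC1=C(/C=C/C(C)=C/C=C/C(C)=C/C=C/C=C(C)/C=C/C=C(C)/C=C/C2=C(C)[C@H](N(N)S(=O)(=O)c3ccccc3[N+](=O)[O-])CCC2(C)C)C(C)(C)CC[C@H]1N(N)S(=O)(=O)c1ccccc1[N+](=O)[O-] | intermediate
6 | (4R,4'R)-4,4'-bis(diazenyl)-β,β-carotene | CC1=C(/C=C/C(C)=C/C=C/C(C)=C/C=C/C=C(C)/C=C/C=C(C)/C=C/C2=C(C)[C@H](N=N)CCC2(C)C)C(C)(C)CC[C@H]1N=N | intermediate
7 | (6R,6'R)-ε,ε-carotene (all-E) | CC1=CCCC(C)(C)[C@H]1/C=C/C(C)=C/C=C/C(C)=C/C=C/C=C(C)/C=C/C=C(C)/C=C/[C@H]1C(C)=CCCC1(C)C | target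

## Step count and risks

Total step count: 3. Longest linear sequence: 3 steps (1 → 2 → 4 → 7).

The three steps most likely to fail, most risky first:

Step 2 (the proposed new C–N bond formation). It can fail by proton loss from the cation (3,4-didehydro and retro-dehydro carotenoids), by poor facial control at C4, by capture of the cation along the chain, or by E/Z scrambling of the cation. An imperfect selectivity per site is partly forgiven, because the two sites amplify the ee of the chiral diastereomer and the meso adduct is removed by crystallisation. The fallback uses known chemistry; it sets out from compound 1 and comes back to the route at compound 4. Compound 1 is reduced with catecholborane and (R)-Me-CBS oxazaborolidine (toluene/CH2Cl2, −78 °C; the alkenyl side acts as the large group) to (4S,4'S)-isozeaxanthin F1. F1 is then coupled with 3 under Mitsunobu conditions (PPh3, DEAD, THF, 0 °C); SN2 inversion at both carbinols gives the same (4R,4'R) adduct 4. Stereocontrol then comes from a reagent-controlled ketone reduction and a stereospecific C–N bond formation instead of from the ion-pair catalyst.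

Step 3. The C4–N bond of 4 or 5 may re-ionise in the ionising, protic medium (loss of ee or solvolysis), the sulfinic acid set free may attack the polyene, or the diazene may decompose by a radical path. The fallback sets out from compound 2 and comes back at compound 6. The catalysis of step 2 is run at −40 °C with 2-nitrobenzenesulfonyl hydrazide (NBSH, 2.1 equiv) in place of 3, with norbornene added as a diimide trap. This gives (4R,4'R)-4,4'-bis[2-(2-nitrophenylsulfonyl)hydrazin-1-yl]-β,β-carotene F2, which needs no hydrolysis. Et3N is added cold and the flask is warmed to 23 °C; base-induced loss of sulfinic acid in aprotic medium gives 6, which goes on to 7. If the sulfonamide nitrogen attacks instead, the product is 5, which collapses the same way.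

Step 1. The risk is low but real: 1 is poorly soluble, so half-reduced material can persist, and 2 dehydrates easily on acidic silica. The fallback sets out from compound 1 and comes back at compound 4 without isolating a free diol. Compound 1 is reduced with DIBAL-H (CH2Cl2, −78 °C) and the aluminium alkoxides are acetylated in the same flask (Ac2O, pyridine, DMAP) to isozeaxanthin diacetate F3 (mixture of stereoisomers). F3 is a crystalline, storable cation precursor that is submitted to the step 2 catalyst (acetic acid instead of water as the leaving group, no sieves) to give 4.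

## Further compounds

F1 | step 2 | (4S,4'S)-isozeaxanthin, (all-E,4S,4'S)-β,β-carotene-4,4'-diol | CC1=C(/C=C/C(C)=C/C=C/C(C)=C/C=C/C=C(C)/C=C/C=C(C)/C=C/C2=C(C)[C@@H](O)CCC2(C)C)C(C)(C)CC[C@@H]1O
F2 | step 3 | (4R,4'R)-4,4'-bis[2-(2-nitrophenylsulfonyl)hydrazin-1-yl]-β,β-carotene | CC1=C(/C=C/C(C)=C/C=C/C(C)=C/C=C/C=C(C)/C=C/C=C(C)/C=C/C2=C(C)[C@H](NNS(=O)(=O)c3ccccc3[N+](=O)[O-])CCC2(C)C)C(C)(C)CC[C@H]1NNS(=O)(=O)c1ccccc1[N+](=O)[O-]
F3 | step 1 | isozeaxanthin diacetate, (all-E)-β,β-carotene-4,4'-diyl diacetate (mixture of 4,4' stereoisomers) | CC1=C(/C=C/C(C)=C/C=C/C(C)=C/C=C/C=C(C)/C=C/C=C(C)/C=C/C2=C(C)C(OC(C)=O)CCC2(C)C)C(C)(C)CCC1OC(C)=O
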